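# Leachianone A: route through a temporary dihydrocoumarin lactone

## Analysis of the target

Leachianone A is a flavanone. Ring A is a phloroglucinol-derived benzene ring with free hydroxyls at C5 and C7 and a lavandulyl chain at C8. Ring C is the dihydropyranone, and it carries ring B (4-hydroxy-2-methoxyphenyl) at C2. There are two stereocentres: C2 (S), which is benzylic and bound to O1, and C2'' (R) in the chain, which bears H, the isopropenyl group, the prenyl CH2 and the benzylic C1''H2. They lie five bonds apart (C2–O1–C8a–C8–C1''–C2''), so neither can direct the other and each must be set by a reagent.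

The sensitive points are:
- C2 is lost under base through reversible opening of ring C to the 2'-hydroxychalcone.
- The two alkenes forbid hydrogenolysis and, once protonated, are captured by a neighbouring phenol to give a chroman.
- C2'' becomes epimerisable whenever C8'' is a carbonyl.

Two things make the synthesis hard. First, the chain must sit at C8 and not at C6, and these positions differ only in their relation to O1. Second, C2'' is an acyclic centre whose three carbon substituents are of similar size.

The route rests on one structural feature. C2'' is β to ring A through C1'', and the isopropenyl carbon C8'' can close a six-membered ring with the oxygen on C8a (O, C8a, C8, C1'', C2'', C8''). At the acid oxidation level C8'' can therefore be held as a dihydrocoumarin lactone. The C1''–C2'' bond and the O–C8'' bond then form together on an ortho-quinone methide. When the lactone is opened, its oxygen is the only free phenol on ring A and identifies O1.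

## Retrosynthetic reasoning

**23 from 22.** The last operation cuts only the three O–CH2OMe acetals. Methoxymethyl ethers are chosen because they survive fluoride, organomagnesium reagents, the titanium methylidene and amine bases. Benzyl ethers could not be removed beside the alkenes, and silyl ethers would not survive the fluoride of the key step.

**22 from 18 and 21.** The C2–C1' bond is cut. C2 is the base-labile centre, so it is made as late as possible, and ring B arrives complete. The forward reaction is an enantioface-selective aryl transfer to C2 of chromone 18. Closing O1–C2 from a chalcone instead would give weaker control of the same centre. Boronic acid 21 comes from phenol 19 through bromide 20.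

**18 from 14 through 15, 16 and 17.** Three bonds of ring C are cut: O1–C2 (oxa-Michael closure of ynone 17), C3–C4 (acetylide addition to aldehyde 15) and C4–C4a (formylation of phenol 14). In 14 the only free hydroxyl is the future O1. A magnesium phenoxide delivers formaldehyde only to its free ortho carbon, which is C4a, and C6 is left alone. A direct Friedel–Crafts or Fries acetylation is not used here. It needs Lewis acids that would strip the acetals and close the phenol onto the isopropenyl group, and it would not tell C4a from C6.

**14 from 9 through 10, 11, 12 and 13.** These are changes of oxidation level at C8''. The lactone carbonyl of 9 is C8''. Opening to amide 10 frees the phenol, a methyl nucleophile gives ketone 12, and a non-basic titanium methylidene gives the isopropenyl group of 13. The methylenation must be non-basic because C2'' is α to the ketone in 12. The phenol is silylated in 11–13, since a free phenol would add to the ketone as a cyclic hemiketal and would destroy the titanium reagent.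

**9 from 5 and 7 through 8.** C1''–C2'' and O–C8'' are cut together. This turns the acyclic stereocentre into a face-selective reaction of a chiral enolate equivalent, which the carbene catalyst makes from 7. The electrophile 8 has a single reactive carbon. The alternative cut at C8–C1'' (arene plus a chiral lavandulyl electrophile) would leave the C8/C6 question open and would need the chain stereocentre from a separate sequence.

**5 from 1 and 7 from 6.** Aldehyde 1 already has the three oxygens and the one-carbon handle. Selective bis-acetalisation (2), silylation of the chelated hydroxyl (3), reduction (4) and bromination give 5. Acid 6 is activated as acyl imidazole 7.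

## Alternatives that were turned down

**Alternative 1: ring A built by benzannulation.**
- Disconnection: C4a–C5 and C8–C8a.
- Forward key step: the lavandulyl-bearing bis(silyloxy)diene A2 adds to the sulfinyl-activated alkene of the chiral dihydropyranone A3. Loss of PhSOH and methanol aromatises ring A and gives A1, one acetal away from the target.
- For it: it is the most convergent of the plans. The C8/C6 question does not arise, because the chain position is written into A2. C2 can be set early in A3 by a reliable asymmetric hetero-Diels–Alder reaction. On these three points it is stronger than the chosen route.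
- Against it: the alkene of A3 is a vinylogous ester and a poor dienophile even with the sulfinyl group. A 4-substituted diene such as A2 is less reactive and hydrolytically fragile. The adduct holds O1 β to the C4 ketone, so expulsion of O1 (opening of ring C) competes with loss of PhSOH. A2 still needs the C2'' stereocentre from a separate asymmetric sequence.
- Comparison: the chosen route buys ring A. It solves C2'' and the regiochemistry in one catalytic step on simple compounds, at the cost of a longer linear sequence.

**Alternative 2: ring C from an alkoxy ortho-quinone methide and a styrene.**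
- Disconnection: O1–C2 and C3–C4.
- Forward key step: salicylaldehyde A5, trimethyl orthoformate and a chiral N-triflylphosphoramide give a 4-methoxy ortho-quinone methide, which adds styrene A6 to give flavan A4.
- For it: ring C and C2 are made in one catalytic step, with no chromone and no aryl-metal chemistry. The flavan is not base-labile at C2. On these points it is as strong as the chosen endgame or stronger.
- Against it: a strong Brønsted acid meets the isopropenyl and prenyl alkenes of A5, the electron-rich styrene A6 (which oligomerises under acid) and phenolic silyl ethers. The C4 methoxy group of A4 must afterwards be turned into the ketone, which costs two further steps on an oxidation-sensitive nucleus. A5 is the silyl analogue of compound 15, so the plan does not address C2'' or the C8/C6 question.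
- Comparison: it replaces only the endgame of the chosen route, under harsher conditions for the chain.

**Alternative 3: intramolecular aryl ether coupling at O1–C8a.**
- Disconnection: O1–C8a.
- Forward key step: zerovalent palladium (from Pd(OAc)2, a bulky dialkylbiarylphosphine and Cs2CO3) couples the C2 hydroxyl of bromo alcohol A8 with the C8a bromide to give flavanol silyl ether A7.
- For it: C2 is fixed beforehand as a carbinol by mature asymmetric carbonyl chemistry and is carried through with retention. No conjugate addition to a deactivated chromone is needed. On this point it is stronger.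
- Against it: the bromide of A8 is flanked by two carbon substituents on an electron-rich ring, so oxidative addition is slow. The arylpalladium bromide sits beside the isopropenyl alkene, and a 5-exo Heck cyclisation competes with alkoxide binding. β-Hydride elimination from the secondary palladium alkoxide leads to ketone and debromination. Three steps follow A7 (desilylation, oxidation, acetal removal). The hexasubstituted A8 needs its own answer to C2'' and to the regiochemistry.
- Comparison: the chosen route sets C2 by one catalytic step on a ring already closed, and palladium never meets the chain alkenes.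

Key step: step 6

## Route

Assumption: the sense of induction in the two catalyst-controlled steps (6 and 17) follows the accepted models and is to be confirmed on the first run; if it is opposite, the antipodal triazolium salt or bisphosphine is used, since both antipodes of each are available.

Step 1
Reactants: 1 2,4,6-trihydroxybenzaldehyde
Product: 2 2-hydroxy-4,6-bis(methoxymethoxy)benzaldehyde
Conditions: MOMCl (2.1 equiv), iPr2NEt, CH2Cl2, 0 °C to rt
Reagents that add atoms: chloromethyl methyl ether, COCCl
Why: Phenol acetalisation (Williamson-type O-alkylation); the 4-hydroxyl and one ortho hydroxyl react, while the remaining ortho hydroxyl is held by the hydrogen bond to the aldehyde and is left free.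

Step 2
Reactants: 2 2-hydroxy-4,6-bis(methoxymethoxy)benzaldehyde
Product: 3 2-(tert-butyldimethylsilyloxy)-4,6-bis(methoxymethoxy)benzaldehyde
Conditions: TBSCl, imidazole, DMF, rt
Reagents that add atoms: tert-butyldimethylsilyl chloride, CC(C)(C)[Si](C)(C)Cl
Why: Imidazole-promoted silylation of the chelated phenol; this oxygen becomes the fluoride-labile trigger of the key step.

Step 3
Reactants: 3 2-(tert-butyldimethylsilyloxy)-4,6-bis(methoxymethoxy)benzaldehyde
Product: 4 [2-(tert-butyldimethylsilyloxy)-4,6-bis(methoxymethoxy)phenyl]methanol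
Conditions: NaBH4, MeOH/THF, −10 °C
Reagents that add atoms: none
Why: Borohydride reduction of the aldehyde; the low temperature and protic medium keep the alkoxide protonated, so the silyl group should not migrate from the phenol to the benzylic oxygen.

Step 4
Reactants: 4 [2-(tert-butyldimethylsilyloxy)-4,6-bis(methoxymethoxy)phenyl]methanol
Product: 5 2-(tert-butyldimethylsilyloxy)-4,6-bis(methoxymethoxy)benzyl bromide
Conditions: CBr4, PPh3, 2,6-lutidine, CH2Cl2, −20 to 0 °C; filtered cold and used at once
Reagents that add atoms: carbon tetrabromide, BrC(Br)(Br)Br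
Why: Appel reaction under neutral, buffered conditions that spare the acetals; the electron-rich benzylic bromide ionises easily and is therefore carried on as a cold solution without chromatography.

Step 5
Reactants: 6 5-methylhex-4-enoic acid
Product: 7 1-(5-methylhex-4-enoyl)imidazole
Conditions: 1,1'-carbonyldiimidazole, THF, rt
Reagents that add atoms: 1,1'-carbonyldiimidazole, O=C(n1ccnc1)n1ccnc1
Why: Acyl transfer through the mixed carbonic anhydride with loss of CO2; the acyl imidazole is electrophilic enough to acylate a carbene but does not acylate phenoxide quickly in the background.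

Step 6
Reactants: 5 2-(tert-butyldimethylsilyloxy)-4,6-bis(methoxymethoxy)benzyl bromide; 7 1-(5-methylhex-4-enoyl)imidazole
Product: 9 (3R)-5,7-bis(methoxymethoxy)-3-(3-methylbut-2-en-1-yl)-3,4-dihydro-2H-chromen-2-one, via ortho-quinone methide 8 (not isolated)
Conditions: 2-mesityl-5a,10b-dihydro-4H,6H-indeno[2,1-b][1,2,4]triazolo[4,3-d][1,4]oxazin-2-ium tetrafluoroborate (antipode that gives 3R, 15 mol%), CsF, 18-crown-6, THF, −20 °C, slow addition of 5
Reagents that add atoms: none
Why: Fluoride cleaves the Si–O bond of 5 and the phenoxide expels bromide to give 8, while the carbene freed from the triazolium salt is acylated by 7 and the acyl azolium is deprotonated at its α-CH2 to a chiral azolium enolate. The enolate carbon adds to the exocyclic methylene of 8 (Michael addition with re-aromatisation), which forms C1''–C2''; the phenoxide then attacks the acyl azolium carbonyl in a 6-exo-trig acyl substitution, which forms the O–C8'' bond, closes the lactone and releases the carbene. The closest known reaction type is the carbene-catalysed formal [4+2] annulation of in situ ortho-quinone methides with azolium enolates from acyl imidazoles, which gives 3-substituted dihydrocoumarins. The one new stereocentre (C3 of 9, the future C2'') is set by the catalyst: the fused aminoindanol backbone and the N-mesityl group shield one face of the enolate. Regiochemistry needs no control, since 8 has one electrophilic carbon and one phenoxide. Chemoselectivity requires the enolate to intercept 8 faster than fluoride, imidazole or free carbene do, which is the purpose of the slow addition of 5 and the low temperature. The acidic C3–H of 9 is protected from equilibration by a short reaction time and a cold, weakly acidic quench.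

Step 7
Reactants: 9 (3R)-5,7-bis(methoxymethoxy)-3-(3-methylbut-2-en-1-yl)-3,4-dihydro-2H-chromen-2-one
Product: 10 (2R)-2-{[2-hydroxy-4,6-bis(methoxymethoxy)phenyl]methyl}-N-methoxy-N,5-dimethylhex-4-enamide
Conditions: MeNH(OMe)·HCl, AlMe3, CH2Cl2, 0 °C to rt; aqueous potassium sodium tartrate
Reagents that add atoms: N,O-dimethylhydroxylamine hydrochloride, Cl.CNOC
Why: Weinreb aminolysis of an aryl ester lactone by the aluminium amide; the reagent is not basic enough to enolise, so C2'' is kept, and the lactone oxygen is released as the single free phenol.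

Step 8
Reactants: 10 (2R)-2-{[2-hydroxy-4,6-bis(methoxymethoxy)phenyl]methyl}-N-methoxy-N,5-dimethylhex-4-enamide
Product: 11 (2R)-2-{[2-(tert-butyldimethylsilyloxy)-4,6-bis(methoxymethoxy)phenyl]methyl}-N-methoxy-N,5-dimethylhex-4-enamide
Conditions: TBSCl, imidazole, DMF, rt
Reagents that add atoms: tert-butyldimethylsilyl chloride, CC(C)(C)[Si](C)(C)Cl
Why: Phenol silylation; it prevents re-lactonisation, hemiketal formation with the ketone of step 9 and protonolysis of the titanium reagent of step 10, and it stays orthogonal to the acetals.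

Step 9
Reactants: 11 (2R)-2-{[2-(tert-butyldimethylsilyloxy)-4,6-bis(methoxymethoxy)phenyl]methyl}-N-methoxy-N,5-dimethylhex-4-enamide
Product: 12 (3R)-3-{[2-(tert-butyldimethylsilyloxy)-4,6-bis(methoxymethoxy)phenyl]methyl}-6-methylhept-5-en-2-one
Conditions: MeMgBr, THF, −20 to 0 °C; cold aqueous NH4Cl
Reagents that add atoms: methylmagnesium bromide, C[Mg]Br
Why: Weinreb ketone synthesis; the chelated tetrahedral intermediate stops at single addition and releases the ketone only on the cold, near-neutral quench, so the α-stereocentre is not exposed to base.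

Step 10
Reactants: 12 (3R)-3-{[2-(tert-butyldimethylsilyloxy)-4,6-bis(methoxymethoxy)phenyl]methyl}-6-methylhept-5-en-2-one
Product: 13 tert-butyl{3,5-bis(methoxymethoxy)-2-[(2R)-5-methyl-2-(prop-1-en-2-yl)hex-4-en-1-yl]phenoxy}dimethylsilane
Conditions: Cp2TiMe2, toluene, 65–70 °C, dark
Reagents that add atoms: dimethyltitanocene, C[Ti](C)(C1C=CC=C1)C1C=CC=C1
Why: Petasis methylenation; the titanium methylidene formed by α-elimination adds to the ketone and the oxatitanacyclobutane collapses to the 1,1-disubstituted alkene without enolisation, so C2'' keeps its configuration, which a basic phosphorus ylide would put at risk.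

Step 11
Reactants: 13 tert-butyl{3,5-bis(methoxymethoxy)-2-[(2R)-5-methyl-2-(prop-1-en-2-yl)hex-4-en-1-yl]phenoxy}dimethylsilane
Product: 14 3,5-bis(methoxymethoxy)-2-[(2R)-5-methyl-2-(prop-1-en-2-yl)hex-4-en-1-yl]phenol
Conditions: Bu4NF, THF, 0 °C
Reagents that add atoms: none
Why: Fluoride cleavage of the aryl silyl ether; the acetals and alkenes are inert, and the phenol that returns is the future O1.

Step 12
Reactants: 14 3,5-bis(methoxymethoxy)-2-[(2R)-5-methyl-2-(prop-1-en-2-yl)hex-4-en-1-yl]phenol
Product: 15 2-hydroxy-4,6-bis(methoxymethoxy)-3-[(2R)-5-methyl-2-(prop-1-en-2-yl)hex-4-en-1-yl]benzaldehyde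
Conditions: MgCl2, Et3N, (CH2O)n, MeCN, 75 °C; aqueous NH4Cl
Reagents that add atoms: formaldehyde (from paraformaldehyde), C=O
Why: Casnati–Skattebøl ortho-formylation; the magnesium phenoxide binds formaldehyde and delivers it through a six-membered transition state to its only free ortho carbon (C4a), and the hydroxymethyl intermediate is oxidised by a second formaldehyde through hydride transfer, so C6 (para to the phenol) is not touched.

Step 13
Reactants: 15 2-hydroxy-4,6-bis(methoxymethoxy)-3-[(2R)-5-methyl-2-(prop-1-en-2-yl)hex-4-en-1-yl]benzaldehyde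
Product: 16 1-{2-hydroxy-4,6-bis(methoxymethoxy)-3-[(2R)-5-methyl-2-(prop-1-en-2-yl)hex-4-en-1-yl]phenyl}prop-2-yn-1-ol (both carbinol epimers)
Conditions: HC≡CMgBr (3.5 equiv), THF, 0 °C to rt; aqueous NH4Cl
Reagents that add atoms: ethynylmagnesium bromide, C#C[Mg]Br
Why: Grignard addition to the aldehyde after the first equivalent has deprotonated the phenol; the new carbinol centre is removed in the next step, so its configuration does not matter, and the acid-labile product is used crude.

Step 14
Reactants: 16 1-{2-hydroxy-4,6-bis(methoxymethoxy)-3-[(2R)-5-methyl-2-(prop-1-en-2-yl)hex-4-en-1-yl]phenyl}prop-2-yn-1-ol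
Product: 18 5,7-bis(methoxymethoxy)-8-[(2R)-5-methyl-2-(prop-1-en-2-yl)hex-4-en-1-yl]-4H-chromen-4-one, via ynone 17 (not isolated)
Conditions: MnO2, CH2Cl2, rt; filtration; then 4-(dimethylamino)pyridine (10 mol%), DMF, rt
Reagents that add atoms: none
Why: MnO2 oxidises the benzylic, propargylic alcohol selectively; the amine then adds to the terminal ynone carbon and is displaced by the phenol, a net 6-endo-dig oxa-Michael closure that gives the chromone and not the five-membered isomer, under conditions that are neither acidic nor strongly basic.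

Step 15
Reactants: 19 4-bromo-3-methoxyphenol
Product: 20 1-bromo-2-methoxy-4-(methoxymethoxy)benzene
Conditions: MOMCl, iPr2NEt, CH2Cl2, 0 °C to rt
Reagents that add atoms: chloromethyl methyl ether, COCCl
Why: Phenol acetalisation; ring B then carries the same protecting group as ring A, so one final operation frees all three phenols.

Step 16
Reactants: 20 1-bromo-2-methoxy-4-(methoxymethoxy)benzene
Product: 21 [2-methoxy-4-(methoxymethoxy)phenyl]boronic acid
Conditions: n-BuLi, THF, −78 °C; B(OiPr)3; aqueous NH4Cl
Reagents that add atoms: triisopropyl borate, CC(C)OB(OC(C)C)OC(C)C; water, O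
Why: Bromine–lithium exchange is faster than any directed deprotonation, and the aryllithium is trapped as the borate, which mild hydrolysis turns into the boronic acid without loss of the acetal.

Step 17
Reactants: 18 5,7-bis(methoxymethoxy)-8-[(2R)-5-methyl-2-(prop-1-en-2-yl)hex-4-en-1-yl]-4H-chromen-4-one; 21 [2-methoxy-4-(methoxymethoxy)phenyl]boronic acid
Product: 22 (2S)-2-[2-methoxy-4-(methoxymethoxy)phenyl]-5,7-bis(methoxymethoxy)-8-[(2R)-5-methyl-2-(prop-1-en-2-yl)hex-4-en-1-yl]-2,3-dihydro-4H-chromen-4-one
Conditions: [Rh(OH)(L)]2 (3 mol% Rh; L = (S)-2,2'-bis[bis(3,4,5-trifluorophenyl)phosphino]-6,6'-dimethoxy-1,1'-biphenyl), 21 (3 equiv in portions), toluene/H2O, 30 °C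
Reagents that add atoms: none
Why: Hayashi–Miyaura asymmetric 1,4-addition; the aryl group passes from boron to the hydroxorhodium complex, inserts across C2=C3 on the face selected by the electron-poor bisphosphine, and water protonates the rhodium enolate, so no base is present that could open ring C. C2 is set by the ligand alone because C2'' is too far away to interfere, and a minor C2 epimer would be a diastereomer that can be removed.

Step 18
Reactants: 22 (2S)-2-[2-methoxy-4-(methoxymethoxy)phenyl]-5,7-bis(methoxymethoxy)-8-[(2R)-5-methyl-2-(prop-1-en-2-yl)hex-4-en-1-yl]-2,3-dihydro-4H-chromen-4-one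
Product: 23 leachianone A, (2S)-5,7-dihydroxy-2-(4-hydroxy-2-methoxyphenyl)-8-[(2R)-5-methyl-2-(prop-1-en-2-yl)hex-4-en-1-yl]-2,3-dihydro-4H-chromen-4-one
Conditions: HCl (3 M aqueous), MeOH, 40 °C, stopped at full conversion
Reagents that add atoms: none
Why: Acid-catalysed acetal exchange with methanol removes the three methoxymethyl groups (the chelated 5-O first); dilute acid and short exposure should leave the alkenes unprotonated and C2 untouched, and methanol scavenges the formaldehyde equivalent as dimethoxymethane.

## Compound list

1 | 2,4,6-trihydroxybenzaldehyde | O=Cc1c(O)cc(O)cc1O | starting material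
2 | 2-hydroxy-4,6-bis(methoxymethoxy)benzaldehyde | O=Cc1c(O)cc(OCOC)cc1OCOC | intermediate
3 | 2-(tert-butyldimethylsilyloxy)-4,6-bis(methoxymethoxy)benzaldehyde | CC(C)(C)[Si](C)(C)Oc1cc(OCOC)cc(OCOC)c1C=O | intermediate
4 | [2-(tert-butyldimethylsilyloxy)-4,6-bis(methoxymethoxy)phenyl]methanol | CC(C)(C)[Si](C)(C)Oc1cc(OCOC)cc(OCOC)c1CO | intermediate
5 | 2-(tert-butyldimethylsilyloxy)-4,6-bis(methoxymethoxy)benzyl bromide | CC(C)(C)[Si](C)(C)Oc1cc(OCOC)cc(OCOC)c1CBr | intermediate
6 | 5-methylhex-4-enoic acid | CC(C)=CCCC(=O)O | starting material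
7 | 1-(5-methylhex-4-enoyl)imidazole | CC(C)=CCCC(=O)n1ccnc1 | intermediate
8 | 3,5-bis(methoxymethoxy)-6-methylidenecyclohexa-2,4-dien-1-one (ortho-quinone methide) | C=C1C(=O)C=C(OCOC)C=C1OCOC | intermediate (not isolated)
9 | (3R)-5,7-bis(methoxymethoxy)-3-(3-methylbut-2-en-1-yl)-3,4-dihydro-2H-chromen-2-one | O=C1Oc2cc(OCOC)cc(OCOC)c2C[C@H]1CC=C(C)C | intermediate
10 | (2R)-2-{[2-hydroxy-4,6-bis(methoxymethoxy)phenyl]methyl}-N-methoxy-N,5-dimethylhex-4-enamide | CON(C)C(=O)[C@H](CC=C(C)C)Cc1c(O)cc(OCOC)cc1OCOC | intermediate
11 | (2R)-2-{[2-(tert-butyldimethylsilyloxy)-4,6-bis(methoxymethoxy)phenyl]methyl}-N-methoxy-N,5-dimethylhex-4-enamide | CON(C)C(=O)[C@H](CC=C(C)C)Cc1c(O[Si](C)(C)C(C)(C)C)cc(OCOC)cc1OCOC | intermediate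
12 | (3R)-3-{[2-(tert-butyldimethylsilyloxy)-4,6-bis(methoxymethoxy)phenyl]methyl}-6-methylhept-5-en-2-one | CC(=O)[C@H](CC=C(C)C)Cc1c(O[Si](C)(C)C(C)(C)C)cc(OCOC)cc1OCOC | intermediate
13 | tert-butyl{3,5-bis(methoxymethoxy)-2-[(2R)-5-methyl-2-(prop-1-en-2-yl)hex-4-en-1-yl]phenoxy}dimethylsilane | C=C(C)[C@H](CC=C(C)C)Cc1c(O[Si](C)(C)C(C)(C)C)cc(OCOC)cc1OCOC | intermediate
14 | 3,5-bis(methoxymethoxy)-2-[(2R)-5-methyl-2-(prop-1-en-2-yl)hex-4-en-1-yl]phenol | C=C(C)[C@H](CC=C(C)C)Cc1c(O)cc(OCOC)cc1OCOC | intermediate
15 | 2-hydroxy-4,6-bis(methoxymethoxy)-3-[(2R)-5-methyl-2-(prop-1-en-2-yl)hex-4-en-1-yl]benzaldehyde | C=C(C)[C@H](CC=C(C)C)Cc1c(O)c(C=O)c(OCOC)cc1OCOC | intermediate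
16 | 1-{2-hydroxy-4,6-bis(methoxymethoxy)-3-[(2R)-5-methyl-2-(prop-1-en-2-yl)hex-4-en-1-yl]phenyl}prop-2-yn-1-ol (both carbinol epimers) | C=C(C)[C@H](CC=C(C)C)Cc1c(O)c(C(O)C#C)c(OCOC)cc1OCOC | intermediate
17 | 1-{2-hydroxy-4,6-bis(methoxymethoxy)-3-[(2R)-5-methyl-2-(prop-1-en-2-yl)hex-4-en-1-yl]phenyl}prop-2-yn-1-one | C=C(C)[C@H](CC=C(C)C)Cc1c(O)c(C(=O)C#C)c(OCOC)cc1OCOC | intermediate (not isolated)
18 | 5,7-bis(methoxymethoxy)-8-[(2R)-5-methyl-2-(prop-1-en-2-yl)hex-4-en-1-yl]-4H-chromen-4-one | C=C(C)[C@H](CC=C(C)C)Cc1c(OCOC)cc(OCOC)c2c1OC=CC2=O | intermediate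
19 | 4-bromo-3-methoxyphenol | COc1cc(O)ccc1Br | starting material
20 | 1-bromo-2-methoxy-4-(methoxymethoxy)benzene | COCOc1ccc(Br)c(OC)c1 | intermediate
21 | [2-methoxy-4-(methoxymethoxy)phenyl]boronic acid | COCOc1ccc(B(O)O)c(OC)c1 | intermediate
22 | (2S)-2-[2-methoxy-4-(methoxymethoxy)phenyl]-5,7-bis(methoxymethoxy)-8-[(2R)-5-methyl-2-(prop-1-en-2-yl)hex-4-en-1-yl]-2,3-dihydro-4H-chromen-4-one | C=C(C)[C@H](CC=C(C)C)Cc1c(OCOC)cc(OCOC)c2c1O[C@H](c1ccc(OCOC)cc1OC)CC2=O | intermediate
23 | leachianone A | C=C(C)[C@H](CC=C(C)C)Cc1c(O)cc(O)c2c1O[C@H](c1ccc(O)cc1OC)CC2=O | target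

## Step count and least certain steps

Total: 18 steps. Longest linear sequence: 15 steps (steps 1–4, 6–14, 17 and 18). Step 5 and steps 15–16 are side branches.

**Step 6 (key step).** Three processes can go wrong. The quinone methide 8, stabilised by its two alkoxy donors, may be consumed by fluoride, imidazole, the free carbene or itself before the enolate reaches it. The acidic C3–H of 9 may equilibrate in the basic medium after ring closure, which would erode the enantiomeric purity. Facial selectivity may be poorer for an enolate with a flexible alkyl substituent than for an aryl-substituted one.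
Fallback (auxiliary control in place of catalyst control): the route sets out from 7 and 5 and returns at 9. Acyl imidazole 7 acylates lithiated (4S)-4-benzyl-1,3-oxazolidin-2-one (n-BuLi, THF, −78 °C) to give (4S)-4-benzyl-3-(5-methylhex-4-enoyl)-1,3-oxazolidin-2-one F1. Its sodium enolate (NaN(SiMe3)2, THF, −78 °C) is alkylated by bromide 5 on the face away from the benzyl group (Evans alkylation) to give the (2R)-imide F2. LiOH/H2O2 in THF/H2O removes the auxiliary and the aryl silyl ether to give (2R)-2-{[2-hydroxy-4,6-bis(methoxymethoxy)phenyl]methyl}-5-methylhex-4-enoic acid F3. A carbodiimide (EDC·HCl, CH2Cl2) closes F3 to lactone 9.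

**Step 4.** The electron-rich benzylic bromide may ionise while it is formed or handled. This would lead to self-alkylation, hydrolysis, or acetal cleavage by traces of HBr, and hence to low and variable amounts of 5.
Fallback (a stable leaving group in place of bromide): the route sets out from 4 and returns at 9. Acetylation of 4 (Ac2O, Et3N, DMAP cat.) gives [2-(tert-butyldimethylsilyloxy)-4,6-bis(methoxymethoxy)phenyl]methyl acetate F4, which can be purified and stored. Under the conditions of step 6, fluoride frees the phenoxide, which expels acetate to give the same quinone methide 8 and then 9.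

**Step 12.** The intermediate magnesium salicyl alkoxide may lose its benzylic oxygen and alkylate a second electron-rich ring (diarylmethane formation), or the reaction may stall at the hindered C4a.
Fallback (boron-tethered hydroxymethylation, then oxidation): the route sets out from 14 and returns at 15. PhB(OH)2 and paraformaldehyde with catalytic propionic acid in refluxing toluene (water removed) give 5,7-bis(methoxymethoxy)-8-[(2R)-5-methyl-2-(prop-1-en-2-yl)hex-4-en-1-yl]-2-phenyl-4H-1,3,2-benzodioxaborinine F5. Boron holds both oxygens in F5 and blocks intermolecular alkylation. Exchange with propane-1,3-diol releases 2-(hydroxymethyl)-3,5-bis(methoxymethoxy)-6-[(2R)-5-methyl-2-(prop-1-en-2-yl)hex-4-en-1-yl]phenol F6. MnO2 oxidises F6 to aldehyde 15.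

**Step 14.** The electron-rich phenol may be over-oxidised, or the benzylic propargylic alcohol may ionise on the oxidant surface. Ring closure at the inner alkyne carbon (five-membered ring) is a lesser risk.
Fallback (acetophenone and enaminone in place of the ynone): the route sets out from 15 and returns at 18. MeMgBr gives 1-{2-hydroxy-4,6-bis(methoxymethoxy)-3-[(2R)-5-methyl-2-(prop-1-en-2-yl)hex-4-en-1-yl]phenyl}ethan-1-ol F7. MnO2 gives the corresponding ethan-1-one F8. N,N-Dimethylformamide dimethyl acetal in warm toluene gives the (E)-3-(dimethylamino)prop-2-en-1-one F9. F9 closes to chromone 18 with loss of dimethylamine on silica gel or in acetic acid at rt.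

**Step 17.** Protodeboronation of the ortho-methoxy, electron-rich boronic acid 21 may outrun its transfer to rhodium. Insertion into the donor-deactivated chromone may be slow. Facial control by the ligand may be incomplete.
Fallback (organocopper addition and separation of diastereomers in place of catalyst control): the route sets out from 20 and 18 and returns at 22. Magnesium turnings in THF convert 20 into [2-methoxy-4-(methoxymethoxy)phenyl]magnesium bromide F10. With CuBr·SMe2 and Me3SiCl at −78 °C, F10 adds to C2 of 18 to give the 4-(trimethylsilyloxy)-2H-chromene F11 as both C2 epimers. Mild aqueous hydrolysis gives 22 together with its (2R)-epimer F12. Because C2'' is fixed, the two are diastereomers and are separated by preparative chromatography.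

**Step 18.** Protonation of the isopropenyl or prenyl alkene followed by capture by the 7-hydroxyl would give a chroman. Formaldehyde equivalents may alkylate C6. Acid may open ring C and epimerise C2.
Fallback (silyl transfer under buffered conditions in place of Brønsted acid): the route sets out from 22 and returns at 23. Me3SiOTf and 2,2'-bipyridyl in MeCN at 0 °C convert the three aryl methoxymethyl ethers into trimethylsilyl ethers, which gives (2S)-2-[2-methoxy-4-(trimethylsilyloxy)phenyl]-8-[(2R)-5-methyl-2-(prop-1-en-2-yl)hex-4-en-1-yl]-5,7-bis(trimethylsilyloxy)-2,3-dihydro-4H-chromen-4-one F13. Water at rt hydrolyses F13 to 23 without strong acid or base.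

## Further compounds

F1 | step 6 | (4S)-4-benzyl-3-(5-methylhex-4-enoyl)-1,3-oxazolidin-2-one | CC(C)=CCCC(=O)N1C(=O)OC[C@@H]1Cc1ccccc1
F2 | step 6 | (4S)-4-benzyl-3-[(2R)-2-{[2-(tert-butyldimethylsilyloxy)-4,6-bis(methoxymethoxy)phenyl]methyl}-5-methylhex-4-enoyl]-1,3-oxazolidin-2-one | O=C1OC[C@H](Cc2ccccc2)N1C(=O)[C@H](CC=C(C)C)Cc1c(O[Si](C)(C)C(C)(C)C)cc(OCOC)cc1OCOC
F3 | step 6 | (2R)-2-{[2-hydroxy-4,6-bis(methoxymethoxy)phenyl]methyl}-5-methylhex-4-enoic acid | OC(=O)[C@H](CC=C(C)C)Cc1c(O)cc(OCOC)cc1OCOC
F4 | step 4 | [2-(tert-butyldimethylsilyloxy)-4,6-bis(methoxymethoxy)phenyl]methyl acetate | CC(=O)OCc1c(O[Si](C)(C)C(C)(C)C)cc(OCOC)cc1OCOC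
F5 | step 12 | 5,7-bis(methoxymethoxy)-8-[(2R)-5-methyl-2-(prop-1-en-2-yl)hex-4-en-1-yl]-2-phenyl-4H-1,3,2-benzodioxaborinine | C=C(C)[C@H](CC=C(C)C)Cc1c2OB(c3ccccc3)OCc2c(OCOC)cc1OCOC
F6 | step 12 | 2-(hydroxymethyl)-3,5-bis(methoxymethoxy)-6-[(2R)-5-methyl-2-(prop-1-en-2-yl)hex-4-en-1-yl]phenol | C=C(C)[C@H](CC=C(C)C)Cc1c(O)c(CO)c(OCOC)cc1OCOC
F7 | step 14 | 1-{2-hydroxy-4,6-bis(methoxymethoxy)-3-[(2R)-5-methyl-2-(prop-1-en-2-yl)hex-4-en-1-yl]phenyl}ethan-1-ol (both carbinol epimers) | C=C(C)[C@H](CC=C(C)C)Cc1c(O)c(C(C)O)c(OCOC)cc1OCOC
F8 | step 14 | 1-{2-hydroxy-4,6-bis(methoxymethoxy)-3-[(2R)-5-methyl-2-(prop-1-en-2-yl)hex-4-en-1-yl]phenyl}ethan-1-one | C=C(C)[C@H](CC=C(C)C)Cc1c(O)c(C(C)=O)c(OCOC)cc1OCOC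
F9 | step 14 | (E)-3-(dimethylamino)-1-{2-hydroxy-4,6-bis(methoxymethoxy)-3-[(2R)-5-methyl-2-(prop-1-en-2-yl)hex-4-en-1-yl]phenyl}prop-2-en-1-one | C=C(C)[C@H](CC=C(C)C)Cc1c(O)c(C(=O)/C=C/N(C)C)c(OCOC)cc1OCOC
F10 | step 17 | [2-methoxy-4-(methoxymethoxy)phenyl]magnesium bromide | COCOc1ccc([Mg]Br)c(OC)c1
F11 | step 17 | {2-[2-methoxy-4-(methoxymethoxy)phenyl]-5,7-bis(methoxymethoxy)-8-[(2R)-5-methyl-2-(prop-1-en-2-yl)hex-4-en-1-yl]-2H-chromen-4-yl}oxytrimethylsilane (both C2 epimers) | C=C(C)[C@H](CC=C(C)C)Cc1c(OCOC)cc(OCOC)c2c1OC(c1ccc(OCOC)cc1OC)C=C2O[Si](C)(C)C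
F12 | step 17 | (2R)-2-[2-methoxy-4-(methoxymethoxy)phenyl]-5,7-bis(methoxymethoxy)-8-[(2R)-5-methyl-2-(prop-1-en-2-yl)hex-4-en-1-yl]-2,3-dihydro-4H-chromen-4-one | C=C(C)[C@H](CC=C(C)C)Cc1c(OCOC)cc(OCOC)c2c1O[C@@H](c1ccc(OCOC)cc1OC)CC2=O
F13 | step 18 | (2S)-2-[2-methoxy-4-(trimethylsilyloxy)phenyl]-8-[(2R)-5-methyl-2-(prop-1-en-2-yl)hex-4-en-1-yl]-5,7-bis(trimethylsilyloxy)-2,3-dihydro-4H-chromen-4-one | C=C(C)[C@H](CC=C(C)C)Cc1c(O[Si](C)(C)C)cc(O[Si](C)(C)C)c2c1O[C@H](c1ccc(O[Si](C)(C)C)cc1OC)CC2=O
A1 | alternative 1 | leachianone A 4'-methoxymethyl ether | C=C(C)[C@H](CC=C(C)C)Cc1c(O)cc(O)c2c1O[C@H](c1ccc(OCOC)cc1OC)CC2=O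
A2 | alternative 1 | 1-methoxy-1,3-bis(trimethylsilyloxy)buta-1,3-diene carrying the lavandulyl chain at C4 (chain configured as in the target) | C=C(C)[C@H](CC=C(C)C)CC=C(O[Si](C)(C)C)C=C(OC)O[Si](C)(C)C
A3 | alternative 1 | (2S)-2-[2-methoxy-4-(methoxymethoxy)phenyl]-5-(phenylsulfinyl)-2,3-dihydro-4H-pyran-4-one | O=C1C[C@@H](c2ccc(OCOC)cc2OC)OC=C1S(=O)c1ccccc1
A4 | alternative 2 | 2,4-cis-4-methoxy-8-lavandulylflavan tris(tert-butyldimethylsilyl) ether | C=C(C)[C@H](CC=C(C)C)Cc1c(O[Si](C)(C)C(C)(C)C)cc(O[Si](C)(C)C(C)(C)C)c2c1O[C@H](c1ccc(O[Si](C)(C)C(C)(C)C)cc1OC)C[C@@H]2OC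
A5 | alternative 2 | 4,6-bis(tert-butyldimethylsilyloxy)-2-hydroxy-3-[(2R)-5-methyl-2-(prop-1-en-2-yl)hex-4-en-1-yl]benzaldehyde | C=C(C)[C@H](CC=C(C)C)Cc1c(O)c(C=O)c(O[Si](C)(C)C(C)(C)C)cc1O[Si](C)(C)C(C)(C)C
A6 | alternative 2 | tert-butyl(4-ethenyl-3-methoxyphenoxy)dimethylsilane | C=Cc1ccc(O[Si](C)(C)C(C)(C)C)cc1OC
A7 | alternative 3 | 2,4-cis-8-lavandulylflavan-4-ol tert-butyldimethylsilyl ether, tris(methoxymethyl) protected | C=C(C)[C@H](CC=C(C)C)Cc1c(OCOC)cc(OCOC)c2c1O[C@H](c1ccc(OCOC)cc1OC)C[C@@H]2O[Si](C)(C)C(C)(C)C
A8 | alternative 3 | 3-{2-bromo-4,6-bis(methoxymethoxy)-3-[(2R)-5-methyl-2-(prop-1-en-2-yl)hex-4-en-1-yl]phenyl}-3-(tert-butyldimethylsilyloxy)-1-[2-methoxy-4-(methoxymethoxy)phenyl]propan-1-ol (configured as in A7) | C=C(C)[C@H](CC=C(C)C)Cc1c(OCOC)cc(OCOC)c(c1Br)[C@@H](O[Si](C)(C)C(C)(C)C)C[C@H](O)c1ccc(OCOC)cc1OC
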